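**Plan**
- Retrosynthesis: the four phenols are unmasked last (two 2-nitrobenzenesulfonates on ring B, two MOM ethers on ring A). Ring C is then cut in one [3+3] disconnection at O1–C2 and C4–C4a, giving phenol 6 (ring A) and the (R)-β-lactone 10 (ring B with C2–C3–C4).
- Enabling feature: C2–C3–C4 of ring C is a β-oxygenated acyl unit, i.e. a latent strained oxetan-2-one in which C2 carries a leaving oxygen and C4 is at the acid level. Ring A is a symmetric 4-prenylphloroglucinol whose O1 is para to the prenyl group and whose two ortho carbons (C4a, C8) are equivalent.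
- Forward: the ring A piece is made by directed ortho-metalation and prenylation (steps 1–4). The ring B piece is made by Suzuki–Miyaura prenylation, sulfonylation and a catalytic asymmetric ketene–aldehyde [2+2] (steps 5–7). Ring C closes in step 8, and deprotection follows in steps 9–10.
- Stereochemistry: C2 is set as (R) in the catalyst-controlled [2+2] and inverted once by SN2 lactone opening to (2S). The sulfonates keep ring B electron-poor so C2 cannot ionise, and the end game avoids basic conditions that would open ring C.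

Key step: step 8

Assumption: O-trimethylsilylquinine is taken to give the (R)-lactone, by analogy with the usual sense of quinine-type catalysts in ketene–aldehyde cycloadditions; O-trimethylsilylquinidine is its mirror-image counterpart. (Abbreviations: MOM = methoxymethyl, Ns = 2-nitrobenzenesulfonyl, prenyl = 3-methylbut-2-en-1-yl.)

Step 1
Reactants: 1 phloroglucinol (benzene-1,3,5-triol)
Product: 2 3,5-bis(methoxymethoxy)phenol
Conditions: MOMCl (2.0 equiv), i-Pr2NEt, CH2Cl2/DMF, 0 °C to rt
Reagents that add atoms: chloromethyl methyl ether, COCCl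
Why: Statistical double Williamson-type O-alkylation of the symmetric triol leaves one hydroxyl free, and the mono- and tris-ethers are separated by chromatography.

Step 2
Reactants: 2 3,5-bis(methoxymethoxy)phenol
Product: 3 [3,5-bis(methoxymethoxy)phenoxy]triisopropylsilane
Conditions: i-Pr3SiCl, imidazole, DMF, rt
Reagents that add atoms: triisopropylsilyl chloride, CC(C)[Si](Cl)(C(C)C)C(C)C
Why: Silylation of the remaining phenol masks the oxygen that later becomes O1, and the bulky silyl group shields its two ortho positions from metalation.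

Step 3
Reactants: 3 [3,5-bis(methoxymethoxy)phenoxy]triisopropylsilane
Product: 5 [3,5-bis(methoxymethoxy)-4-(3-methylbut-2-en-1-yl)phenoxy]triisopropylsilane, via aryllithium 4 (not isolated)
Conditions: n-BuLi, THF, 0 °C; then CuI (10 mol%), prenyl bromide, −78 °C to rt
Reagents that add atoms: prenyl bromide, CC(C)=CCBr
Why: Directed ortho-metalation should occur at the carbon between the two cooperating OMOM groups, and copper-catalysed SN2 alkylation of the aryllithium places the linear prenyl group para to the silyloxy group.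

Step 4
Reactants: 5 [3,5-bis(methoxymethoxy)-4-(3-methylbut-2-en-1-yl)phenoxy]triisopropylsilane
Product: 6 3,5-bis(methoxymethoxy)-4-(3-methylbut-2-en-1-yl)phenol
Conditions: Bu4NF, THF, 0 °C
Reagents that add atoms: none
Why: Fluoride cleaves the aryl silyl ether selectively and frees the single phenol, para to the prenyl group, that is to become O1.

Step 5
Reactants: 7 5-bromo-2,4-dihydroxybenzaldehyde
Product: 8 2,4-dihydroxy-5-(3-methylbut-2-en-1-yl)benzaldehyde
Conditions: prenylB(pin), [1,3-bis(2,6-di(pentan-3-yl)phenyl)imidazol-2-ylidene](3-chloropyridine)palladium dichloride (2 mol%), aq. KOH, THF, 65 °C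
Reagents that add atoms: 3-methylbut-2-enylboronic acid pinacol ester, CC(C)=CCB1OC(C)(C)C(C)(C)O1
Why: Suzuki–Miyaura coupling of the aryl bromide with the prenylboronate under a very bulky N-heterocyclic carbene ligand, which favours coupling at the primary carbon of the allyl unit, should install the linear prenyl group without protection of the phenols.

Step 6
Reactants: 8 2,4-dihydroxy-5-(3-methylbut-2-en-1-yl)benzaldehyde
Product: 9 4-formyl-6-(3-methylbut-2-en-1-yl)-1,3-phenylene bis(2-nitrobenzenesulfonate)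
Conditions: 2-NO2C6H4SO2Cl (2.3 equiv), Et3N, DMAP (cat.), CH2Cl2, 0 °C to rt
Reagents that add atoms: 2-nitrobenzenesulfonyl chloride, O=[N+]([O-])c1ccccc1S(=O)(=O)Cl
Why: Sulfonylation of both phenols gives electron-withdrawing, acid-stable nosylates that deactivate ring B towards benzylic ionisation and can later be removed by thiolate under near-neutral conditions.

Step 7
Reactants: 9 4-formyl-6-(3-methylbut-2-en-1-yl)-1,3-phenylene bis(2-nitrobenzenesulfonate)
Product: 10 (4R)-4-[2,4-bis(2-nitrophenylsulfonyloxy)-5-(3-methylbut-2-en-1-yl)phenyl]oxetan-2-one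
Conditions: AcCl, i-Pr2NEt, O-trimethylsilylquinine (10 mol%), LiClO4, CH2Cl2/Et2O, −78 °C
Reagents that add atoms: acetyl chloride, CC(=O)Cl
Why: Ketene formed in situ from acetyl chloride should add to the electron-poor aldehyde as its chiral ammonium enolate in a cinchona-alkaloid/Lewis-acid catalysed [2+2] cycloaddition (acyl halide–aldehyde cyclocondensation), the alkaloid setting the lactone stereocenter as (R).

Step 8
Reactants: 6 3,5-bis(methoxymethoxy)-4-(3-methylbut-2-en-1-yl)phenol; 10 (4R)-4-[2,4-bis(2-nitrophenylsulfonyloxy)-5-(3-methylbut-2-en-1-yl)phenyl]oxetan-2-one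
Product: 13 (2S)-5,7-bis(methoxymethoxy)-6-(3-methylbut-2-en-1-yl)-2-[2,4-bis(2-nitrophenylsulfonyloxy)-5-(3-methylbut-2-en-1-yl)phenyl]chroman-4-one, via cesium carboxylate 11 (not isolated), via mixed anhydride 12 (not isolated)
Conditions: Cs2CO3, MeCN, rt to 40 °C; then CH2Cl2, (CF3CO)2O, 0 °C to rt
Reagents that add atoms: none
Why: Proposed new method: the cesium phenoxide of 6 should attack C4 of the strained oxetan-2-one 10 in an SN2 alkyl–oxygen cleavage (attack at the acyl carbon only gives an aryl β-alkoxide ester that re-closes to the lactone, so it is a non-productive equilibrium), and the released carboxylate 11 is converted by trifluoroacetic anhydride into the mixed anhydride 12, which acylates the ring A carbon ortho to the new ether oxygen. The closest known reactions are the opening of β-propiolactone and β-butyrolactone by phenoxides to 3-aryloxy acids and the trifluoroacetic-anhydride cyclisation of 3-aryloxypropanoic acids to chroman-4-ones, here joined in one flask on a 4-aryl lactone. Ring C is closed in the second event as a six-membered ring by intramolecular Friedel–Crafts acylation (6-exo-trig at the acyl carbon). C2 is controlled by the (R) stereocenter of the lactone, which is inverted cleanly to (2S); the two nosylates keep ring B electron-poor so that C4 of the lactone cannot ionise to a quinone-methide-type cation, and the four-membered ring keeps the C3–H and C4–O bonds out of an anti-periplanar arrangement so that elimination to the cinnamate is disfavoured. The step needs O-alkylation at the oxygen para to the prenyl group and acylation next to it: in 6 this is the only free oxygen and its two ortho carbons are equivalent and each flanked by an OMOM group, so only the 6-prenyl chromanone can form. Neither prenyl group has a free ortho hydroxyl to cyclise onto, and the acid formed is buffered by cesium trifluoroacetate.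

Step 9
Reactants: 13 (2S)-5,7-bis(methoxymethoxy)-6-(3-methylbut-2-en-1-yl)-2-[2,4-bis(2-nitrophenylsulfonyloxy)-5-(3-methylbut-2-en-1-yl)phenyl]chroman-4-one
Product: 14 (2S)-5,7-dihydroxy-6-(3-methylbut-2-en-1-yl)-2-[2,4-bis(2-nitrophenylsulfonyloxy)-5-(3-methylbut-2-en-1-yl)phenyl]chroman-4-one
Conditions: 3 M aq. HCl, MeOH/THF, 45 °C
Reagents that add atoms: none
Why: Acid-catalysed transacetalisation in methanol should remove both MOM ethers, while the electron-poor ring B prevents ionisation at C2 and its prenyl group has no free ortho hydroxyl to cyclise onto.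

Step 10
Reactants: 14 (2S)-5,7-dihydroxy-6-(3-methylbut-2-en-1-yl)-2-[2,4-bis(2-nitrophenylsulfonyloxy)-5-(3-methylbut-2-en-1-yl)phenyl]chroman-4-one
Product: 15 (2S)-2-[2,4-dihydroxy-5-(3-methylbut-2-en-1-yl)phenyl]-5,7-dihydroxy-6-(3-methylbut-2-en-1-yl)chroman-4-one (CNP0320454.1)
Conditions: PhSH (8 equiv), K2CO3 (3 equiv), DMF, 0 °C to rt
Reagents that add atoms: none
Why: Thiophenolate should displace the sulfonyl group from the nitroarene by nucleophilic aromatic ipso-substitution and the aryl sulfite so formed loses sulfur dioxide, freeing both phenols in a medium buffered by excess thiol so that no phenoxide-driven opening of ring C, and hence no racemisation at C2, is expected.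

**Compound list**
1 | phloroglucinol (benzene-1,3,5-triol) | Oc1cc(O)cc(O)c1 | starting material
2 | 3,5-bis(methoxymethoxy)phenol | COCOc1cc(O)cc(OCOC)c1 | intermediate
3 | [3,5-bis(methoxymethoxy)phenoxy]triisopropylsilane | COCOc1cc(OCOC)cc(O[Si](C(C)C)(C(C)C)C(C)C)c1 | intermediate
4 | [2,6-bis(methoxymethoxy)-4-(triisopropylsilyloxy)phenyl]lithium | [Li]c1c(OCOC)cc(O[Si](C(C)C)(C(C)C)C(C)C)cc1OCOC | intermediate
5 | [3,5-bis(methoxymethoxy)-4-(3-methylbut-2-en-1-yl)phenoxy]triisopropylsilane | CC(C)=CCc1c(OCOC)cc(O[Si](C(C)C)(C(C)C)C(C)C)cc1OCOC | intermediate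
6 | 3,5-bis(methoxymethoxy)-4-(3-methylbut-2-en-1-yl)phenol | CC(C)=CCc1c(OCOC)cc(O)cc1OCOC | intermediate
7 | 5-bromo-2,4-dihydroxybenzaldehyde | O=Cc1cc(Br)c(O)cc1O | starting material
8 | 2,4-dihydroxy-5-(3-methylbut-2-en-1-yl)benzaldehyde | CC(C)=CCc1cc(C=O)c(O)cc1O | intermediate
9 | 4-formyl-6-(3-methylbut-2-en-1-yl)-1,3-phenylene bis(2-nitrobenzenesulfonate) | CC(C)=CCc1cc(C=O)c(OS(=O)(=O)c2ccccc2[N+](=O)[O-])cc1OS(=O)(=O)c1ccccc1[N+](=O)[O-] | intermediate
10 | (4R)-4-[2,4-bis(2-nitrophenylsulfonyloxy)-5-(3-methylbut-2-en-1-yl)phenyl]oxetan-2-one | CC(C)=CCc1cc([C@H]2CC(=O)O2)c(OS(=O)(=O)c2ccccc2[N+](=O)[O-])cc1OS(=O)(=O)c1ccccc1[N+](=O)[O-] | intermediate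
11 | cesium (3S)-3-[3,5-bis(methoxymethoxy)-4-(3-methylbut-2-en-1-yl)phenoxy]-3-[2,4-bis(2-nitrophenylsulfonyloxy)-5-(3-methylbut-2-en-1-yl)phenyl]propanoate | [Cs+].[O-]C(=O)C[C@H](Oc1cc(OCOC)c(CC=C(C)C)c(OCOC)c1)c1cc(CC=C(C)C)c(OS(=O)(=O)c2ccccc2[N+](=O)[O-])cc1OS(=O)(=O)c1ccccc1[N+](=O)[O-] | intermediate
12 | mixed anhydride of the (3S)-acid of 11 with trifluoroacetic acid | O=C(OC(=O)C(F)(F)F)C[C@H](Oc1cc(OCOC)c(CC=C(C)C)c(OCOC)c1)c1cc(CC=C(C)C)c(OS(=O)(=O)c2ccccc2[N+](=O)[O-])cc1OS(=O)(=O)c1ccccc1[N+](=O)[O-] | intermediate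
13 | (2S)-5,7-bis(methoxymethoxy)-6-(3-methylbut-2-en-1-yl)-2-[2,4-bis(2-nitrophenylsulfonyloxy)-5-(3-methylbut-2-en-1-yl)phenyl]chroman-4-one | CC(C)=CCc1cc([C@@H]2CC(=O)c3c(cc(OCOC)c(CC=C(C)C)c3OCOC)O2)c(OS(=O)(=O)c2ccccc2[N+](=O)[O-])cc1OS(=O)(=O)c1ccccc1[N+](=O)[O-] | intermediate
14 | (2S)-5,7-dihydroxy-6-(3-methylbut-2-en-1-yl)-2-[2,4-bis(2-nitrophenylsulfonyloxy)-5-(3-methylbut-2-en-1-yl)phenyl]chroman-4-one | CC(C)=CCc1cc([C@@H]2CC(=O)c3c(cc(O)c(CC=C(C)C)c3O)O2)c(OS(=O)(=O)c2ccccc2[N+](=O)[O-])cc1OS(=O)(=O)c1ccccc1[N+](=O)[O-] | intermediate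
15 | (2S)-2-[2,4-dihydroxy-5-(3-methylbut-2-en-1-yl)phenyl]-5,7-dihydroxy-6-(3-methylbut-2-en-1-yl)chroman-4-one | CC(C)=CCc1cc([C@@H]2CC(=O)c3c(cc(O)c(CC=C(C)C)c3O)O2)c(O)cc1O | target

**Totals**
Total step count: 10. Longest linear sequence: 7 steps (steps 1, 2, 3, 4, 8, 9, 10).

**Steps most likely to fail**

Step 8. The phenoxide may attack a sulfonate sulfur or the nitroarene instead of C4 (transfer or loss of a nosyl group). Substitution at the hindered, ortho-substituted benzylic carbon may be too slow. The acid formed in the anhydride stage may cleave a MOM ether or add to a prenyl alkene. The fallback uses known stepwise chemistry, sets out from 10 and 6 and returns at 13. Acid-catalysed methanolysis of 10 (MeOH, camphorsulfonic acid cat., acyl–oxygen cleavage with the stereocenter untouched) should give methyl (3R)-3-hydroxy-3-[2,4-bis(2-nitrophenylsulfonyloxy)-5-(3-methylbut-2-en-1-yl)phenyl]propanoate F1. Mitsunobu etherification of F1 with 6 (PPh3, diisopropyl azodicarboxylate, toluene, 0 °C) should give, with inversion, methyl (3S)-3-[3,5-bis(methoxymethoxy)-4-(3-methylbut-2-en-1-yl)phenoxy]-3-[2,4-bis(2-nitrophenylsulfonyloxy)-5-(3-methylbut-2-en-1-yl)phenyl]propanoate F2. Neutral ester cleavage with Me3SnOH (1,2-dichloroethane, 70 °C) should give the (3S)-acid F3, and trifluoroacetic anhydride in CH2Cl2 at 0 °C then closes ring C by Friedel–Crafts acylation to 13.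

Step 7. Conversion may be low, the facial selectivity of the ammonium enolate addition to an ortho-substituted aryl aldehyde may be poor, and ketene may dimerise. The fallback sets out from 9 and returns at 10. Roskamp homologation of 9 with allyl diazoacetate (SnCl2 cat., CH2Cl2) should give allyl 3-oxo-3-[2,4-bis(2-nitrophenylsulfonyloxy)-5-(3-methylbut-2-en-1-yl)phenyl]propanoate F4. Noyori asymmetric transfer hydrogenation (RuCl(p-cymene)[(R,R)-TsDPEN], TsDPEN = N-tosyl-1,2-diphenylethylenediamine, HCO2H/Et3N) should give allyl (3R)-3-hydroxy-3-[2,4-bis(2-nitrophenylsulfonyloxy)-5-(3-methylbut-2-en-1-yl)phenyl]propanoate F5, with the sense of hydride delivery known for aryl ketones. Deallylation with Pd(PPh3)4 and morpholine should give (3R)-3-hydroxy-3-[2,4-bis(2-nitrophenylsulfonyloxy)-5-(3-methylbut-2-en-1-yl)phenyl]propanoic acid F6. Lactonisation through carboxyl activation (PhSO2Cl, pyridine, 0 °C, retention at the carbinol carbon) then gives 10.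

Step 9. The 6-prenyl group may cyclise under acid onto the freed 5- or 7-hydroxyl (chroman formation), or HCl or methanol may add to the alkenes. The fallback avoids protic acid, sets out from 13 and returns at 14. Treatment of 13 with Et3SiOTf and 2,2'-bipyridyl (CH2Cl2, 0 °C) should exchange both aryl MOM ethers for silyl ethers and give (2S)-5,7-bis(triethylsilyloxy)-6-(3-methylbut-2-en-1-yl)-2-[2,4-bis(2-nitrophenylsulfonyloxy)-5-(3-methylbut-2-en-1-yl)phenyl]chroman-4-one F7. Desilylation of F7 with HF·pyridine in THF/pyridine at 0 °C then gives 14.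

**Further compounds**
F1 | step 8 | methyl (3R)-3-hydroxy-3-[2,4-bis(2-nitrophenylsulfonyloxy)-5-(3-methylbut-2-en-1-yl)phenyl]propanoate | COC(=O)C[C@@H](O)c1cc(CC=C(C)C)c(OS(=O)(=O)c2ccccc2[N+](=O)[O-])cc1OS(=O)(=O)c1ccccc1[N+](=O)[O-]
F2 | step 8 | methyl (3S)-3-[3,5-bis(methoxymethoxy)-4-(3-methylbut-2-en-1-yl)phenoxy]-3-[2,4-bis(2-nitrophenylsulfonyloxy)-5-(3-methylbut-2-en-1-yl)phenyl]propanoate | COC(=O)C[C@H](Oc1cc(OCOC)c(CC=C(C)C)c(OCOC)c1)c1cc(CC=C(C)C)c(OS(=O)(=O)c2ccccc2[N+](=O)[O-])cc1OS(=O)(=O)c1ccccc1[N+](=O)[O-]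
F3 | step 8 | (3S)-3-[3,5-bis(methoxymethoxy)-4-(3-methylbut-2-en-1-yl)phenoxy]-3-[2,4-bis(2-nitrophenylsulfonyloxy)-5-(3-methylbut-2-en-1-yl)phenyl]propanoic acid | OC(=O)C[C@H](Oc1cc(OCOC)c(CC=C(C)C)c(OCOC)c1)c1cc(CC=C(C)C)c(OS(=O)(=O)c2ccccc2[N+](=O)[O-])cc1OS(=O)(=O)c1ccccc1[N+](=O)[O-]
F4 | step 7 | allyl 3-oxo-3-[2,4-bis(2-nitrophenylsulfonyloxy)-5-(3-methylbut-2-en-1-yl)phenyl]propanoate | C=CCOC(=O)CC(=O)c1cc(CC=C(C)C)c(OS(=O)(=O)c2ccccc2[N+](=O)[O-])cc1OS(=O)(=O)c1ccccc1[N+](=O)[O-]
F5 | step 7 | allyl (3R)-3-hydroxy-3-[2,4-bis(2-nitrophenylsulfonyloxy)-5-(3-methylbut-2-en-1-yl)phenyl]propanoate | C=CCOC(=O)C[C@@H](O)c1cc(CC=C(C)C)c(OS(=O)(=O)c2ccccc2[N+](=O)[O-])cc1OS(=O)(=O)c1ccccc1[N+](=O)[O-]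
F6 | step 7 | (3R)-3-hydroxy-3-[2,4-bis(2-nitrophenylsulfonyloxy)-5-(3-methylbut-2-en-1-yl)phenyl]propanoic acid | OC(=O)C[C@@H](O)c1cc(CC=C(C)C)c(OS(=O)(=O)c2ccccc2[N+](=O)[O-])cc1OS(=O)(=O)c1ccccc1[N+](=O)[O-]
F7 | step 9 | (2S)-5,7-bis(triethylsilyloxy)-6-(3-methylbut-2-en-1-yl)-2-[2,4-bis(2-nitrophenylsulfonyloxy)-5-(3-methylbut-2-en-1-yl)phenyl]chroman-4-one | CC(C)=CCc1cc([C@@H]2CC(=O)c3c(cc(O[Si](CC)(CC)CC)c(CC=C(C)C)c3O[Si](CC)(CC)CC)O2)c(OS(=O)(=O)c2ccccc2[N+](=O)[O-])cc1OS(=O)(=O)c1ccccc1[N+](=O)[O-]
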